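The data are calculated for substances that don't exist, noise included.

What has gone into a flask is still substrate, has become target, or is missing from both. So you can reckon target by subtraction, from what is left and what is lost.

the same everywhere: free catalyst 1.2 mM
- north-east: substrate 0.38 M (fed, over 2.5 min); run made earlier
- flask: substrate 0.25 M (fed, over 2.5 min); time 2.5 min

north-east run (percent of the substrate charged)

| time / s | target / % | substrate / % |
|---|---|---|
| 12.0 | 4.4 | 3.8 |
| 25.0 | 10.1 | 5.8 |
| 30.0 | 12.4 | 6.6 |
| 50.0 | 21.1 | 9.8 |

(readings scatter by 0.5 percentage points)

* amount of target in percent of the substrate charged, at 15 s, 50 s and 2.5 min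

- percentages count the whole charge, also what has not yet gone in

By 50.0 s the north-east run had taken in 33.3% of its charge and showed 21.1% target and 9.8% substrate, so 2.4 percentage points was missing, on readings scattering by 0.5 points. Between 12.0 s and 50.0 s target grew at 1.67 mM s⁻¹, while substrate rose from 14.4 mM to 37.2 mM. I read that steady rate as what this much catalyst was seen to sustain, a reading that may stand below its ceiling (Vmax). This flask is fed at 1.67 mM s⁻¹, which gives 0.998 for the load, the feed rate divided by that read rate. The north-east run, fed at 2.53 mM s⁻¹, had 1.52.

Now build this flask up. With the main step by itself, target keeps pace with the feed, which gives 10.0%, 33.3% and 100% at the asked times. Add a standing stock of substrate: if the 14.4 mM of the first north-east reading is what the catalyst needs, that is 5.78% of this charge, and the end falls to 94.2%. Add the loss: the north-east run was missing 7.30% of what had gone in, and the same share here leaves 86.9% at the end. I apply this to the end point and make no such reckoning for the early times.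

The forecast gives 6.7%, 27% and 87%, and its ground is this: “The flask feed is 1.67 mM/s, just under Vmax, so substrate should level off near 14 mM.”

The flask gives 6.89%, 28.4% and 88.8%, within the margin of the forecast.

    substrate + free catalyst → catalyst intermediate A (k = 580 M⁻¹ s⁻¹)
    catalyst intermediate A ⇌ catalyst intermediate B (K = 14.0, k = 100 s⁻¹)
    catalyst intermediate B → free catalyst + target (k = 1.90 s⁻¹)
    substrate + target → side product (k = 0.0580 M⁻¹ s⁻¹)

Substrate in this flask stood at 4.00% at 1.25 min and 3.59% at 2.50 min, a level stock at a load of 0.998. The north-east run, at 1.52, had substrate climbing, and at 50.0 s it held 21.1% target out of 33.3% fed.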